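**Plan**

- Cuts: first C12–C13 (butenolide coupling), then C1–C10 and C2–C3 of ring A together, which excises a C1–C2 acrylate unit. The remaining cuts are C9–C11, C10=C20, C4–C5 and C8–C17, all on a purchased six-membered ring B.
- Forward: ring B (C5–C10) is bought as a cyclohexenone and substituted one carbon unit at a time. Ring A is annulated onto it in the key step, and the butenolide is coupled last.
- Enabling feature: the methyl-bearing ring-fusion carbon C10 and the C3 carbinol stand 1,4 to each other across C5 and the C4 gem-dimethyl carbon. An exocyclic C10=CH2 (the future C20 methyl) and a C3 aldehyde on ring B are therefore the two ends between which a two-carbon acceptor can be inserted by hydrogen-atom transfer, Giese addition and aldol closure.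
- Stereochemistry: C6 is bought (S). C5 is set anti to it by conjugate addition, C8 by equilibration, C9 by equatorial attack on the ring B chair, and C10 by radical addition anti to the C5 and C9 substituents. C3 and C6 are set together at the end by α-face hydride delivery to a 3,6-dione.
- Helpers: a nitrile as masked C3 aldehyde; CO2Me on C2 (activates the acceptor, removed by Krapcho reaction); TBS on O6; Bpin on C12 (keeps the side chain saturated through the radical step and is the coupling handle).

Key step: step 7

Remark: atoms carry labdane numbers from the start (C1–C10 decalin, C11–C16 side chain, C17 on C8, C18/C19 on C4, C20 on C10); α is the face of the C9 hydroxyl and β the face of the C10 methyl in the target.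
Assumption: (S)-4-(tert-butyldimethylsilyloxy)cyclohex-2-en-1-one is taken as a purchasable single enantiomer.

**Step 1**
Reactants: 1 (S)-4-(tert-butyldimethylsilyloxy)cyclohex-2-en-1-one
Product: 3 (4S)-4-(tert-butyldimethylsilyloxy)-6-methylcyclohex-2-en-1-one (both C8 epimers), via lithium dienolate 2 (not isolated)
Conditions: LiN(i-Pr)2, THF, −78 °C; MeI, −78 → −30 °C
Reagents that add atoms: iodomethane, CI
Why: Kinetic α′-deprotonation of the enone gives the cross-conjugated lithium dienolate, which is C-methylated (enolate alkylation); the new C8 centre may form as an epimer mixture because it is equilibrated in step 2.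

**Step 2**
Reactants: 3 (4S)-4-(tert-butyldimethylsilyloxy)-6-methylcyclohex-2-en-1-one (both C8 epimers); 4 2-methylpropanenitrile
Product: 6 ring B keto nitrile [9-oxo / 8α-methyl / 6α-OTBS / 5β-(2-cyanopropan-2-yl) / all equatorial], via C8-epimeric ketone mixture 5 (not isolated)
Conditions: 4, LiN(i-Pr)2, THF, −78 °C; DMPU, then 3, −78 → −20 °C; NH4Cl (aq); then NaOMe (cat.), MeOH, 23 °C
Reagents that add atoms: none
Why: Michael addition of the tertiary α-cyano carbanion (metalated nitrile, thermodynamic 1,4-adduct) should occur anti to the adjacent C6 silyloxy group and so set C5, and methoxide epimerisation α to the ketone should then move the C8 methyl into the equatorial position, cis to OTBS.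

**Step 3**
Reactants: 6 ring B keto nitrile
Product: 10 ring B α-methylene ketone [9-oxo / 10-methylidene / 8α-methyl / 6α-OTBS / 5β-(2-cyanopropan-2-yl)], via lithium enolate 7 (not isolated), via Mannich base 8 (not isolated), via ammonium iodide 9 (not isolated)
Conditions: LiN(i-Pr)2, THF, −78 °C; [CH2=NMe2]I, −78 → 0 °C; MeI, Et2O, 23 °C; NaHCO3, CH2Cl2/H2O, 23 °C
Reagents that add atoms: N,N-dimethylmethyleneiminium iodide, C=[N+](C)C.[I-]
Why: Kinetic deprotonation at the less substituted α-carbon C10 (CH2 versus the C8 methine), Mannich reaction, N-methylation and E1cB loss of trimethylamine (Eschenmoser methylenation) should install the exocyclic C10=CH2 without a new stereocentre; bicarbonate is mild enough to leave C8 and the exocyclic double bond in place.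

**Step 4**
Reactants: 10 ring B α-methylene ketone; 11 vinylmagnesium bromide
Product: 12 ring B tertiary allylic alcohol [9α-hydroxy / 9β-vinyl / 10-methylidene / 8α-methyl / 6α-OTBS / 5β-(2-cyanopropan-2-yl)]
Conditions: CeCl3, THF, −78 °C; 11, −78 → −40 °C; NH4Cl (aq)
Reagents that add atoms: none
Why: 1,2-Addition of the weakly basic vinylcerium reagent (organocerium addition) to the chair-locked ketone should follow the equatorial trajectory on the β face, away from the axial hydrogens at C5 and C7 and unhindered by the flat C10 methylene, which places the vinyl group equatorial (trans to the C8 methyl) and the C9 hydroxyl axial (α).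

**Step 5**
Reactants: 12 ring B tertiary allylic alcohol
Product: 13 ring B boronate [9α-hydroxy / 9β-(2-(4,4,5,5-tetramethyl-1,3,2-dioxaborolan-2-yl)ethyl) / 10-methylidene / 8α-methyl / 6α-OTBS / 5β-(2-cyanopropan-2-yl)]
Conditions: HBpin, [Ir(cod)Cl]2 (cat.), dppe (cat.), CH2Cl2, 23 °C; NH4Cl (aq)
Reagents that add atoms: pinacolborane, CC1(C)OBOC1(C)C
Why: Iridium-catalysed anti-Markovnikov hydroboration is selective for the monosubstituted vinyl group over the hindered 1,1-disubstituted C10 methylene and turns the radical-sensitive alkene into a saturated C12 boronate that later serves as the coupling handle; no stereocentre is formed.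

**Step 6**
Reactants: 13 ring B boronate
Product: 15 ring B aldehyde [2-methylpropanal unit C3/C4 on C5β / 9α-hydroxy / 9β-(2-Bpin-ethyl) / 10-methylidene / 8α-methyl / 6α-OTBS], via aldimine 14 (not isolated)
Conditions: i-Bu2AlH, toluene, −78 → 0 °C; KNaC4H4O6 (aq), 23 °C
Reagents that add atoms: water, O
Why: Half-reduction of the hindered tertiary nitrile stops at the N-alumino aldimine, which hydrolysis converts into the non-enolisable neopentyl aldehyde C3 (nitrile-to-aldehyde reduction); the first equivalent of hydride only deprotonates the C9 hydroxyl.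

**Step 7**
Reactants: 15 ring B aldehyde; 16 methyl acrylate
Product: 19 trans-decalin β-hydroxy ester [2-CO2Me and 3-OH of undefined configuration / 4,4-dimethyl / 5α-H / 6α-OTBS / 8α-methyl / 9α-hydroxy / 9β-(2-Bpin-ethyl) / 10β-methyl], via C10 radical 17 (not isolated), via C2 radical 18 (not isolated)
Conditions: 16 (excess), Fe(acac)3 (30 mol %), PhSi(Oi-Pr)H2, EtOH, 0 → 23 °C
Reagents that add atoms: none
Why: An iron hydride formed from Fe(acac)3 and the silane transfers a hydrogen atom to the CH2 terminus of the C10 methylene (which becomes the C20 methyl), the tertiary radical 17 adds to methyl acrylate (Giese addition, C1–C10), the α-ester radical 18 is reduced by divalent iron to an iron enolate, and this enolate adds to the C3 aldehyde (aldol, C2–C3). The closest known reaction type is the hydrogen-atom-transfer-initiated radical-polar crossover annulation of γ,δ-unsaturated carbonyl compounds with electron-poor alkenes (Mukaiyama-type HAT, Giese addition, intramolecular aldol). Ring A is closed in the aldol event as a 6-(enolexo)-exo-trig cyclisation through a chair in which C1 and C4 are both equatorial on ring B, so the new ring is trans-fused. C10 is controlled by the ring B chair: the acrylate should approach the planar radical on the α face, anti to the equatorial C4 unit on C5 and to the equatorial side chain on C9, which places C1 trans to C4 and the methyl axial (β); C2 and C3 are expected to be cis from a metal-bridged closed aldol transition state, but neither is relied on because both are re-set in steps 9 to 11. The step needs Giese addition to outrun simple reduction of the hindered radical and aldol closure to outrun protonation of the enolate; excess acrylate serves the first, the non-enolisable neopentyl aldehyde held close by the C4 gem-dimethyl group serves the second, and the hydroboration of step 5 has left the C10 methylene as the only alkene that can accept a hydrogen atom.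

**Step 8**
Reactants: 19 trans-decalin β-hydroxy ester
Product: 20 decalin triol ester [2-CO2Me / 3-OH / 6α-OH / 9α-OH / 9β-(2-Bpin-ethyl)]
Conditions: Bu4NF, THF, 0 → 23 °C
Reagents that add atoms: none
Why: Fluoride-induced cleavage of the silyl ether (desilylation) frees the equatorial 6α-hydroxyl; the β-hydroxy ester and the boronate are expected to tolerate the conditions.

**Step 9**
Reactants: 20 decalin triol ester
Product: 21 decalin 3,6-dione β-keto ester [2-CO2Me / 3-oxo / 6-oxo / 9α-OH / 9β-(2-Bpin-ethyl)]
Conditions: Dess–Martin periodinane, NaHCO3, CH2Cl2, 23 °C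
Reagents that add atoms: none
Why: Dess–Martin oxidation converts both secondary alcohols (C3 and C6) into ketones while the tertiary C9 hydroxyl cannot react; this deliberately erases the C3 and C6 configurations and turns the helper ester into a β-keto ester ready for removal.

**Step 10**
Reactants: 21 decalin 3,6-dione β-keto ester
Product: 22 decalin 3,6-dione [3-oxo / 6-oxo / 5α-H / 8α-methyl / 9α-OH / 9β-(2-Bpin-ethyl) / 10β-methyl]
Conditions: LiCl, DMSO/H2O, 130 °C
Reagents that add atoms: none
Why: Krapcho dealkoxycarbonylation (chloride attack on the ester methyl, then loss of CO2 from the β-keto carboxylate) removes the activating group from C2; C5 is now α to the C6 ketone, but the trans ring fusion is the thermodynamically preferred one, so equilibration should not change it.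

**Step 11**
Reactants: 22 decalin 3,6-dione
Product: 23 decalin triol [3β-OH / 6β-OH / 9α-OH / 9β-(2-Bpin-ethyl)]
Conditions: NaBH4, MeOH, 0 °C
Reagents that add atoms: none
Why: Borohydride should deliver hydride to both carbonyls from the α face, because the β face is screened by the axial methyl groups on C10 and C4; this gives the equatorial 3β-alcohol and the axial 6β-alcohol in one operation (substrate-controlled ketone reduction).

**Step 12**
Reactants: 23 decalin triol
Product: 24 decalin 3β,6β-diacetate [9α-OH free / 9β-(2-Bpin-ethyl)]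
Conditions: Ac2O, DMAP, pyridine, 50 °C
Reagents that add atoms: acetic anhydride, CC(=O)OC(C)=O
Why: Nucleophile-catalysed acylation under forcing conditions esterifies both secondary hydroxyls, the hindered axial 6β-OH included, while the tertiary 9α-OH stays free.

**Step 13**
Reactants: 24 decalin 3β,6β-diacetate
Product: 25 decalin 6β-monoacetate [3β-OH / 6β-OAc / 9α-OH / 9β-(2-Bpin-ethyl)]
Conditions: K2CO3 (cat.), MeOH, 0 → 23 °C
Reagents that add atoms: none
Why: Carbonate-catalysed methanolysis (transesterification) should cleave the equatorial 3β-acetate much faster than the axial 6β-acetate, which is shielded by the two syn-axial methyl groups.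

**Step 14**
Reactants: 25 decalin 6β-monoacetate; 26 3-bromofuran-2(5H)-one
Product: 27 6β-acetoxy-3β,9α-dihydroxylabd-13-en-16,15-olide (CNP0513254.1)
Conditions: 26, Pd(dppf)Cl2 (cat.), Ag2O, K2CO3, THF, 70 °C
Reagents that add atoms: none
Why: B-alkyl Suzuki–Miyaura coupling: Ag2O accelerates transmetalation of the primary alkyl pinacol boronate to the alkenylpalladium bromide formed from 26, and reductive elimination forms C12–C13 under conditions that are close to neutral for the acetate and the butenolide.

**Compound list**

1 | (S)-4-(tert-butyldimethylsilyloxy)cyclohex-2-en-1-one | CC(C)(C)[Si](C)(C)O[C@H]1CCC(=O)C=C1 | starting material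
2 | lithium (S)-4-(tert-butyldimethylsilyloxy)cyclohexa-1,5-dien-1-olate (dienolate of 1) | CC(C)(C)[Si](C)(C)O[C@H]1CC=C(O[Li])C=C1 | intermediate
3 | (4S)-4-(tert-butyldimethylsilyloxy)-6-methylcyclohex-2-en-1-one, both epimers at the methyl carbon C8 | CC(C)(C)[Si](C)(C)O[C@H]1CC(C)C(=O)C=C1 | intermediate
4 | 2-methylpropanenitrile (isobutyronitrile) | CC(C)C#N | starting material
5 | 2-[2-(tert-butyldimethylsilyloxy)-4-methyl-5-oxocyclohexyl]-2-methylpropanenitrile, C5 side chain β and trans to 6α-OTBS, C8 undefined | CC(C)(C)[Si](C)(C)O[C@H]1CC(C)C(=O)C[C@@H]1C(C)(C)C#N | intermediate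
6 | 2-[2-(tert-butyldimethylsilyloxy)-4-methyl-5-oxocyclohexyl]-2-methylpropanenitrile, all-equatorial isomer (5β side chain, 6α-OTBS, 8α-methyl) | CC(C)(C)[Si](C)(C)O[C@H]1C[C@@H](C)C(=O)C[C@@H]1C(C)(C)C#N | intermediate
7 | lithium enolate of 6 (C9–OLi, C9=C10) | CC(C)(C)[Si](C)(C)O[C@H]1C[C@@H](C)C(O[Li])=C[C@@H]1C(C)(C)C#N | intermediate
8 | Mannich base: 6 carrying CH2NMe2 on C10 (C10 not defined) | CC(C)(C)[Si](C)(C)O[C@H]1C[C@@H](C)C(=O)C(CN(C)C)[C@@H]1C(C)(C)C#N | intermediate
9 | trimethylammonium iodide of 8 | CC(C)(C)[Si](C)(C)O[C@H]1C[C@@H](C)C(=O)C(C[N+](C)(C)C)[C@@H]1C(C)(C)C#N.[I-] | intermediate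
10 | α-methylene ketone: 2-[2-(tert-butyldimethylsilyloxy)-4-methyl-6-methylidene-5-oxocyclohexyl]-2-methylpropanenitrile (5β side chain, 6α-OTBS, 8α-methyl) | CC(C)(C)[Si](C)(C)O[C@H]1C[C@@H](C)C(=O)C(=C)[C@@H]1C(C)(C)C#N | intermediate
11 | vinylmagnesium bromide | C=C[Mg]Br | starting material
12 | tertiary allylic alcohol: 10 with C9 converted to 9α-hydroxy-9β-vinyl | CC(C)(C)[Si](C)(C)O[C@H]1C[C@@H](C)[C@](O)(C=C)C(=C)[C@@H]1C(C)(C)C#N | intermediate
13 | boronate: 12 with the vinyl group converted to 2-(4,4,5,5-tetramethyl-1,3,2-dioxaborolan-2-yl)ethyl | CC(C)(C)[Si](C)(C)O[C@H]1C[C@@H](C)[C@](O)(CCB2OC(C)(C)C(C)(C)O2)C(=C)[C@@H]1C(C)(C)C#N | intermediate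
14 | aldimine of 15 (C3H=NH) | CC(C)(C)[Si](C)(C)O[C@H]1C[C@@H](C)[C@](O)(CCB2OC(C)(C)C(C)(C)O2)C(=C)[C@@H]1C(C)(C)C=N | intermediate
15 | aldehyde: 13 with the nitrile converted to CHO (C3) | CC(C)(C)[Si](C)(C)O[C@H]1C[C@@H](C)[C@](O)(CCB2OC(C)(C)C(C)(C)O2)C(=C)[C@@H]1C(C)(C)C=O | intermediate
16 | methyl acrylate | C=CC(=O)OC | starting material
17 | tertiary C10 radical from 15 (C20 now methyl) | CC(C)(C)[Si](C)(C)O[C@H]1C[C@@H](C)[C@](O)(CCB2OC(C)(C)C(C)(C)O2)[C](C)[C@@H]1C(C)(C)C=O | intermediate
18 | Giese adduct radical (C10 quaternary, 10β-methyl, radical at C2 α to CO2Me) | CC(C)(C)[Si](C)(C)O[C@H]1C[C@@H](C)[C@](O)(CCB2OC(C)(C)C(C)(C)O2)[C@@](C)(C[CH]C(=O)OC)[C@@H]1C(C)(C)C=O | intermediate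
19 | trans-decalin β-hydroxy ester: methyl 3-hydroxy-4,4-dimethyl decalin-2-carboxylate with 5α-H, 6α-OTBS, 8α-methyl, 9α-OH, 9β-(2-Bpin-ethyl), 10β-methyl; C2 and C3 undefined | CC(C)(C)[Si](C)(C)O[C@H]1C[C@@H](C)[C@](O)(CCB3OC(C)(C)C(C)(C)O3)[C@@]2(C)CC(C(=O)OC)C(O)C(C)(C)[C@H]12 | intermediate
20 | triol ester: 19 with free 6α-OH | O[C@H]1C[C@@H](C)[C@](O)(CCB3OC(C)(C)C(C)(C)O3)[C@@]2(C)CC(C(=O)OC)C(O)C(C)(C)[C@H]12 | intermediate
21 | 3,6-dione β-keto ester (C2 undefined) | O=C1C[C@@H](C)[C@](O)(CCB3OC(C)(C)C(C)(C)O3)[C@@]2(C)CC(C(=O)OC)C(=O)C(C)(C)[C@H]12 | intermediate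
22 | 3,6-dione: 9α-hydroxy-9β-(2-Bpin-ethyl)-4,4,8α,10β-tetramethyl-trans-decalin-3,6-dione | O=C1C[C@@H](C)[C@](O)(CCB3OC(C)(C)C(C)(C)O3)[C@@]2(C)CCC(=O)C(C)(C)[C@H]12 | intermediate
23 | 3β,6β,9α-triol boronate | O[C@@H]1C[C@@H](C)[C@](O)(CCB3OC(C)(C)C(C)(C)O3)[C@@]2(C)CC[C@H](O)C(C)(C)[C@H]12 | intermediate
24 | 3β,6β-diacetate of 23 | CC(=O)O[C@@H]1C[C@@H](C)[C@](O)(CCB3OC(C)(C)C(C)(C)O3)[C@@]2(C)CC[C@H](OC(C)=O)C(C)(C)[C@H]12 | intermediate
25 | 6β-monoacetate: 6β-acetoxy-3β,9α-dihydroxy boronate | CC(=O)O[C@@H]1C[C@@H](C)[C@](O)(CCB3OC(C)(C)C(C)(C)O3)[C@@]2(C)CC[C@H](O)C(C)(C)[C@H]12 | intermediate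
26 | 3-bromofuran-2(5H)-one | O=C1OCC=C1Br | starting material
27 | 6β-acetoxy-3β,9α-dihydroxylabd-13-en-16,15-olide (CNP0513254.1) | CC(=O)O[C@@H]1C[C@@H](C)[C@](O)(CCC2=CCOC2=O)[C@@]2(C)CC[C@H](O)C(C)(C)[C@H]12 | target

**Step count and risks**

Total step count: 14. Longest linear sequence: 14 steps (from 1 to 27).

The three steps most likely to fail:

Step 7. The iron enolate formed after the Giese addition may be protonated by the alcohol solvent before it reaches the hindered neopentyl aldehyde, so the cascade would stop after the first bond. Fallback, setting out from 15: the same hydrogen-atom-transfer Giese coupling with 16 is run in aqueous ethanol so that the enolate is protonated on purpose, giving the open-chain ester F1. Ring A is then closed in a separate polar step, by kinetic ester-enolate formation with LiN(SiMe3)2 in THF at −78 °C and intramolecular aldol addition to the non-enolisable aldehyde. This returns to the route at 19.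

Step 4. Facial selectivity may be poor: axial entry of the small vinyl nucleophile at the α-methylene ketone would give the C9 epimer. Fallback, setting out from 8 (step 3 is stopped before the methylation and 8 is isolated as its equatorial isomer): 11 is added without CeCl3 in CH2Cl2/Et2O, so that magnesium is chelated between the amine and the carbonyl oxygen and the nucleophile enters from the face of the axial C10 hydrogen, giving the amino alcohol F2. N-Oxidation with m-CPBA at 0 °C gives the amine oxide F3, and Cope elimination in THF at 65 °C forms the exocyclic methylene. This returns to the route at 12.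

Step 14. Transmetalation of the primary alkyl pinacol boronate may be slower than base-induced decomposition of the bromobutenolide and protodeboronation. Fallback, setting out from 25: the C–B bond is oxidised with NaBO3 in THF/H2O to the primary alcohol F4. Appel iodination (I2, PPh3, imidazole), selective for the primary hydroxyl, gives the iodide F5. A nickel-catalysed reductive cross-electrophile coupling of F5 with 26 (NiBr2(dme), 4,4′-di-tert-butyl-2,2′-bipyridine, Zn, DMA, 23 °C) needs no base and tolerates the free hydroxyls. This returns to the route at 27.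

**Further compounds**

F1 | step 7 | open-chain Giese ester: methyl 3-(ring B C10)-propanoate with 10β-methyl, C3 aldehyde intact, 9α-OH, 9β-(2-Bpin-ethyl), 8α-methyl, 6α-OTBS | CC(C)(C)[Si](C)(C)O[C@H]1C[C@@H](C)[C@](O)(CCB2OC(C)(C)C(C)(C)O2)[C@@](C)(CCC(=O)OC)[C@@H]1C(C)(C)C=O
F2 | step 4 | amino alcohol: 9α-hydroxy-9β-vinyl-10α-(dimethylaminomethyl) ring B nitrile | CC(C)(C)[Si](C)(C)O[C@H]1C[C@@H](C)[C@](O)(C=C)[C@@H](CN(C)C)[C@@H]1C(C)(C)C#N
F3 | step 4 | amine oxide of F2 | CC(C)(C)[Si](C)(C)O[C@H]1C[C@@H](C)[C@](O)(C=C)[C@@H](C[N+](C)(C)[O-])[C@@H]1C(C)(C)C#N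
F4 | step 14 | primary alcohol: 6β-acetoxy-3β,9α,12-trihydroxy-13,14,15,16-tetranorlabdane | CC(=O)O[C@@H]1C[C@@H](C)[C@](O)(CCO)[C@@]2(C)CC[C@H](O)C(C)(C)[C@H]12
F5 | step 14 | primary iodide: 6β-acetoxy-3β,9α-dihydroxy-12-iodo-13,14,15,16-tetranorlabdane | CC(=O)O[C@@H]1C[C@@H](C)[C@](O)(CCI)[C@@]2(C)CC[C@H](O)C(C)(C)[C@H]12
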